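**Plan**

Atoms are numbered as they stand in the target SMILES (C1 to C29, O6, O22, O28).
Enabling feature: in the bicyclo[2.2.2]octene (bridgeheads C14 and C25; bridges C15=C16, C26–C27, C13–C29) the alkene bridge C15=C16 carries the lactone carbons C23 and C17, so it is the trace of an alkyne that bore an ester and a pentanoyl group.
Retrosynthesis: open the cyclohexene-fused butenolide (C7–C9 and C7–O6 by carbonylation, C5–C10 by acylation), then the O22–C17 enol-lactone bond (dehydration of a keto acid), then C14–C15 and C16–C25 ([4+2]), and last C13–C14 and C25–C29 (first [4+2]).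
Forward: cyclohexenone and a 2-silyloxybutadiene give the cis-decalin; oxidation, ketalisation and kinetic silylation give the silyloxydiene; the acetylenic keto ester closes the bicyclo[2.2.2]octadiene; the butenolide on C15/C16 is closed next and the one on C9/C10 last.
Stereochemistry: C13/C29 from the catalyst-controlled first cycloaddition, C14/C25 from addition anti to the cis-fused ring, C27 from hydride attack on the open face followed by Mitsunobu inversion, both (Z)-alkenes from thermodynamic control.

Key step: step 8

Assumption: the facial sense of the first cycloaddition is taken from the α-C–H···O binding model of cationic oxazaborolidines with cyclic enones, on which the (S)-catalyst is chosen; should the antipode of the cycloadduct form, the (R)-catalyst is used with no other change.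

**Route**

Step 1
Reactants: 1 but-3-en-2-one
Product: 2 2-(triisopropylsilyloxy)buta-1,3-diene
Conditions: iPr3SiOTf, Et3N, Et2O, 0 °C → rt
Reagents that add atoms: triisopropylsilyl trifluoromethanesulfonate, CC(C)[Si](C(C)C)(C(C)C)OS(=O)(=O)C(F)(F)F
Why: Soft enolisation and O-silylation of the methyl ketone (silyl enol ether formation) should give the 2-silyloxydiene, with no stereocentre involved.

Step 2
Reactants: 2 2-(triisopropylsilyloxy)buta-1,3-diene; 3 cyclohex-2-en-1-one
Product: 4 (4aR,8aS)-6-(triisopropylsilyloxy)-3,4,4a,5,8,8a-hexahydronaphthalen-1(2H)-one (cis-fused; C9 ketone, silyl enol ether C26=C27)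
Conditions: (S)-1-(2-methylphenyl)-3,3-diphenyltetrahydro-1H,3H-pyrrolo[1,2-c][1,3,2]oxazaborole (20 mol%), HN(SO2CF3)2 (20 mol%), CH2Cl2, −20 °C
Reagents that add atoms: none
Why: Cationic oxazaborolidine-catalysed Diels–Alder reaction: the CH2 next to the silyloxy carbon bonds to the enone β-carbon (C13), suprafacial addition makes the ring fusion cis, and the catalyst shields one face of the bound enone so that C13 and C29 are set together.

Step 3
Reactants: 4 (4aR,8aS)-6-(triisopropylsilyloxy)-3,4,4a,5,8,8a-hexahydronaphthalen-1(2H)-one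
Product: 5 (4aR,8aR)-2,3,4,4a,5,8a-hexahydronaphthalene-1,6-dione (cis-fused; C9 ketone, enone C25=C26–C27=O)
Conditions: Pd(OAc)2 (1.1 equiv), MeCN, 40 °C
Reagents that add atoms: none
Why: Saegusa–Ito oxidation: the palladium enolate at C26 can only lose a β-hydrogen from C25, so the enone should form regiospecifically without touching C13 or C29.

Step 4
Reactants: 5 (4aR,8aR)-2,3,4,4a,5,8a-hexahydronaphthalene-1,6-dione
Product: 6 (4aR,8aR)-1,1-ethylenedioxy-1,2,3,4,4a,8a-hexahydronaphthalen-6(5H)-one (C9 dioxolane, enone kept)
Conditions: Me3SiOCH2CH2OSiMe3 (1.5 equiv), Me3SiOTf (5 mol%), CH2Cl2, −78 °C; pyridine quench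
Reagents that add atoms: 1,2-bis(trimethylsilyloxy)ethane, C[Si](C)(C)OCCO[Si](C)(C)C
Why: Noyori ketalisation is much faster at a saturated ketone than at a conjugated one, and the aprotic low-temperature conditions should avoid epimerisation of the doubly activated C29–H.

Step 5
Reactants: 6 (4aR,8aR)-1,1-ethylenedioxy-1,2,3,4,4a,8a-hexahydronaphthalen-6(5H)-one
Product: 8 (4aR,8aS)-6-(tert-butyldimethylsilyloxy)-1,1-ethylenedioxy-1,2,3,4,4a,8a-hexahydronaphthalene (diene C14=C27–C26=C25), via lithium dienolate 7 (not isolated)
Conditions: LiN(iPr)2 (1.1 equiv), THF, −78 °C; then tBuMe2SiCl, DMPU, −78 → 0 °C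
Reagents that add atoms: tert-butyldimethylsilyl chloride, CC(C)(C)[Si](C)(C)Cl
Why: Kinetic α′-deprotonation of the enone at C14 and O-silylation of the cross-conjugated dienolate (silyl dienol ether formation) should give the 2-silyloxy-1,3-diene, the γ-proton at C29 being left in place.

Step 6
Reactants: 9 methyl propiolate; 10 pentanal
Product: 12 methyl 4-hydroxyoct-2-ynoate (racemic), via lithium acetylide 11 (not isolated)
Conditions: LiN(iPr)2, THF, −78 °C; then 10; AcOH quench at −78 °C
Reagents that add atoms: none
Why: 1,2-Addition of the lithium acetylide of the propiolate to the aldehyde is a standard route to 4-hydroxy-2-ynoates; the carbinol centre is removed in the next step.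

Step 7
Reactants: 12 methyl 4-hydroxyoct-2-ynoate
Product: 13 methyl 4-oxooct-2-ynoate
Conditions: Dess–Martin periodinane, CH2Cl2, 0 °C → rt
Reagents that add atoms: none
Why: Dess–Martin oxidation of a propargylic alcohol should give the ynone under neutral conditions that spare the electrophilic alkyne.

Step 8
Reactants: 8 (4aR,8aS)-6-(tert-butyldimethylsilyloxy)-1,1-ethylenedioxy-1,2,3,4,4a,8a-hexahydronaphthalene; 13 methyl 4-oxooct-2-ynoate
Product: 14 bicyclo[2.2.2]octadiene adduct (C15 CO2Me, C16 pentanoyl, silyl enol ether C26=C27, C9 dioxolane; carbocycle C9–C13/C29 cis-fused and syn to the C26=C27 bridge)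
Conditions: 13 (1.3 equiv), toluene (0.5 M), argon, dark, 25 → 60 °C
Reagents that add atoms: none
Why: This is a thermal, concerted but asynchronous Diels–Alder reaction of a 2-silyloxycyclohexa-1,3-diene with an acetylenic keto ester, a known reaction class, in which C14 (the β-carbon of the silyl enol ether, with the largest HOMO coefficient) bonds first to the alkyne carbon β to the ketone and C25 then closes onto the carbon α to the ketone. The new six-membered ring (C14, C15, C16, C25, C26, C27) closes by suprafacial 1,4-addition across the diene termini, which turns the cyclohexadiene into a bicyclo[2.2.2]octa-2,5-diene. The regioselectivity needed, CO2Me on C15 and pentanoyl on C16 (silyloxy carbon C27 para to C16), rests on the ketone being the stronger acceptor than the ester. The new bridgehead stereocentres C14 and C25 are set by the face of approach: the cis-fused ring residues C12 and C9 (with its dioxolane) cover one face of the diene, so the alkyne should add to the face that bears H13 and H29. The carbocycle therefore ends up syn to the C26=C27 bridge and anti to the new C15=C16 bridge, as the target requires. The moderate temperature should keep the adduct from retro-[4+2] loss of the C13–C29 bridge (Alder–Rickert fragmentation).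

Step 9
Reactants: 14 bicyclo[2.2.2]octadiene adduct
Product: 15 C27 ketone (bicyclo[2.2.2]oct-5-en-2-one with C15 CO2Me, C16 pentanoyl, C9 dioxolane)
Conditions: Bu4NF (1.1 equiv), AcOH (1.5 equiv), THF, 0 °C
Reagents that add atoms: none
Why: Buffered fluoride cleavage of the silyl enol ether with C-protonation at C26 should free the ketone while the dioxolane and the ene-keto ester stay intact.

Step 10
Reactants: 15 C27 ketone
Product: 16 C27 alcohol with the hydroxyl pointing to the C13–C29 bridge (27-epimer of the target configuration)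
Conditions: NaBH4 (0.5 equiv), MeOH/CH2Cl2 1:1, −78 °C
Reagents that add atoms: none
Why: Chemoselective borohydride reduction of a saturated ketone in the presence of a conjugated one: hydride should enter from the face turned to the C15=C16 bridge because the other face is blocked by C12H2, which places the hydroxyl on the hindered side.

Step 11
Reactants: 16 C27 alcohol (hydroxyl toward the C13–C29 bridge)
Product: 17 C27 4-nitrobenzoate with the oxygen pointing to the C15=C16 bridge (target configuration at C27)
Conditions: PPh3, diisopropyl azodicarboxylate, 4-nitrobenzoic acid, THF, 0 °C → rt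
Reagents that add atoms: 4-nitrobenzoic acid, OC(=O)c1ccc(cc1)[N+](=O)[O-]
Why: Mitsunobu inversion: the carboxylate should displace the alkoxyphosphonium group by SN2 from the open face next to the alkene bridge, which sets C27 as in the target.

Step 12
Reactants: 17 C27 4-nitrobenzoate
Product: 19 C9-keto C27-hydroxy pseudoacid (5-butyl-5-hydroxybutenolide on C15=C16; lactol carbon C17 as a mixture of epimers), via dioxolane hydroxy keto acid 18 (not isolated)
Conditions: LiOH·H2O (5 equiv), THF/MeOH/H2O, rt; then 2 M HCl to pH 1, THF, 40 °C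
Reagents that add atoms: lithium hydroxide, [Li+].[OH-]; water, O
Why: Saponification cleaves both esters (the methyl ester with help from the neighbouring ketone), and acidification should close the cis γ-keto acid to its ring tautomer and hydrolyse the dioxolane (ester hydrolysis, lactol formation, ketal hydrolysis).

Step 13
Reactants: 19 C9-keto C27-hydroxy pseudoacid
Product: 20 C9-keto C27-hydroxy (Z)-butylidene butenolide (C17=C18 formed)
Conditions: TsOH·H2O (10 mol%), toluene, 4 Å molecular sieves, 80 °C
Reagents that add atoms: none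
Why: Acid-catalysed dehydration of a γ-hydroxybutenolide through the acyloxy-stabilised cation should give the γ-alkylidene butenolide, the (Z)-isomer (propyl chain syn to O22) being the thermodynamic one.

Step 14
Reactants: 20 C9-keto C27-hydroxy (Z)-butylidene butenolide
Product: 21 C27 tert-butyldimethylsilyl ether of 20
Conditions: tBuMe2SiCl, imidazole, DMF, rt
Reagents that add atoms: tert-butyldimethylsilyl chloride, CC(C)(C)[Si](C)(C)Cl
Why: Silylation of the secondary alcohol on its open face protects O28 for the enolate and triflation chemistry that follows.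

Step 15
Reactants: 21 C27 silyl ether ketone
Product: 22 C10-pentanoyl β-diketone (largely as the chelated ring enol C9(OH)=C10)
Conditions: MgBr2·OEt2 (2.5 equiv), iPr2NEt (3 equiv), 1-pentanoyl-1H-benzotriazole (1.3 equiv; from pentanoyl chloride and 1H-benzotriazole), CH2Cl2, rt
Reagents that add atoms: 1-pentanoyl-1H-benzotriazole, CCCCC(=O)n1nnc2ccccc21
Why: Soft-enolisation C-acylation of a ketone: only acylation at the CH2 carbon C10 gives an enolisable diketone that is held as its magnesium chelate, and the amine base should be too weak to harm the enol lactone.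

Step 16
Reactants: 22 C10-pentanoyl β-diketone
Product: 23 C9 enol triflate (C9=C10 in the ring, pentanoyl on C10)
Conditions: (CF3SO2)2O (1.1 equiv), Et3N (1.5 equiv), CH2Cl2, −78 °C
Reagents that add atoms: trifluoromethanesulfonic anhydride, O=S(=O)(OS(=O)(=O)C(F)(F)F)C(F)(F)F
Why: O-Triflation of the endocyclic enol of a 2-acylcyclohexanone should give the ring vinyl triflate, in which the ring holds the acyl group cis to the triflate.

Step 17
Reactants: 23 C9 enol triflate
Product: 24 O28-tert-butyldimethylsilyl ether of the target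
Conditions: Pd(OAc)2 (5 mol%), 1,3-bis(diphenylphosphino)propane (6 mol%), CO (1 atm), Et3N (2 equiv), DMF, 60 °C
Reagents that add atoms: carbon monoxide, [C-]#[O+]
Why: Palladium-catalysed carbonylative lactonisation: oxidative addition of zerovalent palladium to the vinyl triflate, CO insertion and capture of the acyl-palladium species by the enol oxygen of the cis pentanoyl group should close the second butenolide, the (Z)-alkene C4=C5 being the stable isomer.

Step 18
Reactants: 24 O28-silyl ether of the target
Product: 25 CNP0289078.1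
Conditions: HF·pyridine, THF, 0 °C → rt
Reagents that add atoms: none
Why: Acidic fluoride desilylation frees the C27 hydroxyl under conditions that enol lactones tolerate.

**Compound list**

1 | but-3-en-2-one | CC(=O)C=C | starting material
2 | 2-(triisopropylsilyloxy)buta-1,3-diene | C=CC(=C)O[Si](C(C)C)(C(C)C)C(C)C | intermediate
3 | cyclohex-2-en-1-one | O=C1C=CCCC1 | starting material
4 | (4aR,8aS)-6-(triisopropylsilyloxy)-3,4,4a,5,8,8a-hexahydronaphthalen-1(2H)-one | O=C1CCC[C@@H]2CC(O[Si](C(C)C)(C(C)C)C(C)C)=CC[C@H]12 | intermediate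
5 | (4aR,8aR)-2,3,4,4a,5,8a-hexahydronaphthalene-1,6-dione | O=C1CCC[C@@H]2CC(=O)C=C[C@H]12 | intermediate
6 | (4aR,8aR)-1,1-ethylenedioxy-1,2,3,4,4a,8a-hexahydronaphthalen-6(5H)-one | O1CCOC12CCC[C@@H]3CC(=O)C=C[C@H]23 | intermediate
7 | lithium dienolate of 6 (C14=C27(OLi)–C26=C25) | O1CCOC12CCC[C@@H]3C=C([O-])C=C[C@H]23.[Li+] | intermediate
8 | (4aR,8aS)-6-(tert-butyldimethylsilyloxy)-1,1-ethylenedioxy-1,2,3,4,4a,8a-hexahydronaphthalene | O1CCOC12CCC[C@@H]3C=C(O[Si](C)(C)C(C)(C)C)C=C[C@H]23 | intermediate
9 | methyl propiolate | C#CC(=O)OC | starting material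
10 | pentanal | CCCCC=O | starting material
11 | lithium acetylide of methyl propiolate | [Li+].[C-]#CC(=O)OC | intermediate
12 | methyl 4-hydroxyoct-2-ynoate (racemic) | CCCCC(O)C#CC(=O)OC | intermediate
13 | methyl 4-oxooct-2-ynoate | CCCCC(=O)C#CC(=O)OC | intermediate
14 | bicyclo[2.2.2]octadiene adduct (C15 CO2Me, C16 pentanoyl, silyl enol ether C26=C27, C9 dioxolane) | O1CCOC12CCC[C@@H]3[C@H]4C(C(=O)OC)=C(C(=O)CCCC)[C@H](C=C4O[Si](C)(C)C(C)(C)C)[C@H]23 | intermediate
15 | C27 ketone | O1CCOC12CCC[C@@H]3[C@H]4C(C(=O)OC)=C(C(=O)CCCC)[C@H](CC4=O)[C@H]23 | intermediate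
16 | C27 alcohol, hydroxyl toward the C13–C29 bridge | O1CCOC12CCC[C@@H]3[C@H]4C(C(=O)OC)=C(C(=O)CCCC)[C@H](C[C@H]4O)[C@H]23 | intermediate
17 | C27 4-nitrobenzoate, oxygen toward the C15=C16 bridge | O1CCOC12CCC[C@@H]3[C@H]4C(C(=O)OC)=C(C(=O)CCCC)[C@H](C[C@@H]4OC(=O)c5ccc(cc5)[N+](=O)[O-])[C@H]23 | intermediate
18 | dioxolane hydroxy keto acid | O1CCOC12CCC[C@@H]3[C@H]4C(C(=O)O)=C(C(=O)CCCC)[C@H](C[C@@H]4O)[C@H]23 | intermediate
19 | C9-keto C27-hydroxy pseudoacid (5-butyl-5-hydroxybutenolide on C15=C16) | O=C1CCC[C@@H]2[C@H]3C4=C(C(O)(CCCC)OC4=O)[C@H](C[C@@H]3O)[C@H]12 | intermediate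
20 | C9-keto C27-hydroxy (Z)-butylidene butenolide | O=C1CCC[C@@H]2[C@H]3C4=C(/C(=C/CCC)OC4=O)[C@H](C[C@@H]3O)[C@H]12 | intermediate
21 | C27 tert-butyldimethylsilyl ether of 20 | O=C1CCC[C@@H]2[C@H]3C4=C(/C(=C/CCC)OC4=O)[C@H](C[C@@H]3O[Si](C)(C)C(C)(C)C)[C@H]12 | intermediate
22 | C10-pentanoyl β-diketone (drawn as diketone; C10 unassigned, enolised) | O=C1C(C(=O)CCCC)CC[C@@H]2[C@H]3C4=C(/C(=C/CCC)OC4=O)[C@H](C[C@@H]3O[Si](C)(C)C(C)(C)C)[C@H]12 | intermediate
23 | C9 enol triflate | FC(F)(F)S(=O)(=O)OC1=C(C(=O)CCCC)CC[C@@H]2[C@H]3C4=C(/C(=C/CCC)OC4=O)[C@H](C[C@@H]3O[Si](C)(C)C(C)(C)C)[C@H]12 | intermediate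
24 | O28-tert-butyldimethylsilyl ether of the target | CCC/C=C1\OC(=O)C2=C1CC[C@@H]1[C@H]3C4=C(/C(=C/CCC)OC4=O)[C@H](C[C@@H]3O[Si](C)(C)C(C)(C)C)[C@H]21 | intermediate
25 | CNP0289078.1 (13S,14S,25R,27S,29R in SMILES numbering; both butylidene groups Z) | CCC/C=C1\OC(=O)C2=C1CC[C@@H]1[C@H]3C4=C(/C(=C/CCC)OC4=O)[C@H](C[C@@H]3O)[C@H]21 | target

**Count and risks**

Total step count: 18. Longest linear sequence: 16 steps (steps 1 to 5, then 8 to 18); steps 6 and 7 form the two-step dienophile branch.

Step 8. The ester may compete with the ketone for control of the first bond, so regiocontrol may leak, and prolonged heating may trigger retro-[4+2] loss of the cyclohexene bridge. The fallback sets out from 8 and uses a dienophile with a single acceptor. Commercial hept-1-yn-3-ol is oxidised with Dess–Martin periodinane to hept-1-yn-3-one F1, which is brominated at the alkyne terminus (N-bromosuccinimide, AgNO3 cat., acetone) to 1-bromohept-1-yn-3-one F2. Cycloaddition of F2 with 8 in toluene should place bromine on C15 and the pentanoyl group on C16 in the bromo adduct F3. Buffered fluoride cleavage (Bu4NF, AcOH) gives the bromo enone ketone F4. Methoxycarbonylation of its vinyl bromide (Pd(OAc)2, 4,5-bis(diphenylphosphino)-9,9-dimethylxanthene, CO, MeOH, Et3N, 70 °C) returns to the route at 15.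

Step 11. Activation of the shielded C27 hydroxyl by the phosphonium reagent may be slow, which would lead to recovered alcohol or to acylation with retention. The fallback sets out from 16 and replaces the Mitsunobu reaction by sulfonate displacement with an oxygen nucleophile that needs no ester cleavage. (CF3SO2)2O and pyridine in CH2Cl2 at −20 °C give the C27 triflate F5. Bu4N(NO2) in toluene/MeCN at rt displaces it with inversion to the nitrite ester F6, which hydrolyses on aqueous work-up to the inverted hydroxy keto ester F7. The conditions of step 12 convert F7 into 18 and then 19, where the route is rejoined.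

Step 17. The acyl-palladium species may be intercepted by adventitious water or lose CO before the enol oxygen closes the ring, and the alkene geometry may erode. The fallback sets out from 23 and separates carbonylation from ring closure. Hydroxycarbonylation (Pd(OAc)2, 1,1′-bis(diphenylphosphino)ferrocene, KOAc, CO 1 atm, DMSO, 60 °C, aqueous work-up) gives the acid, which should close at once with the cis pentanoyl group to the silyl-protected pseudoacid F8. Dehydration as in step 13 (TsOH·H2O cat., toluene, 80 °C) returns to the route at 24; a butenolide opened on the way would re-close under the same conditions.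

Further compounds
F1 | step 8 | hept-1-yn-3-one | CCCCC(=O)C#C
F2 | step 8 | 1-bromohept-1-yn-3-one | CCCCC(=O)C#CBr
F3 | step 8 | bromo adduct (C15 Br, C16 pentanoyl, silyl enol ether C26=C27, C9 dioxolane) | O1CCOC12CCC[C@@H]3[C@H]4C(Br)=C(C(=O)CCCC)[C@H](C=C4O[Si](C)(C)C(C)(C)C)[C@H]23
F4 | step 8 | bromo enone ketone (C15 Br, C16 pentanoyl, C27 ketone, C9 dioxolane) | O1CCOC12CCC[C@@H]3[C@H]4C(Br)=C(C(=O)CCCC)[C@H](CC4=O)[C@H]23
F5 | step 11 | C27 triflate of 16 | O1CCOC12CCC[C@@H]3[C@H]4C(C(=O)OC)=C(C(=O)CCCC)[C@H](C[C@H]4OS(=O)(=O)C(F)(F)F)[C@H]23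
F6 | step 11 | C27 nitrite ester, inverted | O1CCOC12CCC[C@@H]3[C@H]4C(C(=O)OC)=C(C(=O)CCCC)[C@H](C[C@@H]4ON=O)[C@H]23
F7 | step 11 | inverted hydroxy keto ester | O1CCOC12CCC[C@@H]3[C@H]4C(C(=O)OC)=C(C(=O)CCCC)[C@H](C[C@@H]4O)[C@H]23
F8 | step 17 | silyl-protected pseudoacid (5-butyl-5-hydroxybutenolide on C9=C10) | CCCCC1(O)OC(=O)C2=C1CC[C@@H]1[C@H]3C4=C(/C(=C/CCC)OC4=O)[C@H](C[C@@H]3O[Si](C)(C)C(C)(C)C)[C@H]21
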